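**Numbering and conventions**

Benzofuran atoms are O1, C2, C3, C3a, C4–C7, C7a, and ring A is its benzo ring. Ring B is the aryl ring on C2, with atoms C1'–C6' (C1' bonded to C2). MOM = methoxymethyl, prenyl = 3-methylbut-2-enyl.

- 1: 1-(3,5-dihydroxyphenyl)ethanone
- 2: 3-chloro-3-methylbut-1-yne
- 3: bis(1,1-dimethylpropargyl) ether of 1
- 4: bis(1,1-dimethylallyl) ether of 1
- 5: mono-rearranged phenol (not isolated)
- 6: 2,6-diprenyl-3,5-dihydroxyacetophenone
- 7: bis-MOM ether of 6
- 8: 3-bromophenol
- 9: 3-bromo-4-iodophenol
- 10: MOM ether of 9
- 11: α-(2-bromoaryl) ketone (not isolated)
- 12: tris-MOM benzofuran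
- 13: mulberrofuran V

## Analysis of the target

Mulberrofuran V (13) is a 2-arylbenzofuran. Ring A carries a hydroxyl at C6, the furan ring (O1, C2, C3, C3a, C7a) is fused to it, and ring B is bonded through C1' to C2. Ring B is pentasubstituted and locally symmetric: prenyl groups at C2' and C6', hydroxyls at C3' and C5', hydrogen only at C4'. There is no stereocentre, and both side-chain olefins end in a gem-dimethyl group, so no olefin geometry has to be set. The sensitive groups are three free phenols (oxidation), two ortho-prenylphenol units that acid closes to chromans, and the electron-rich furan C3. Late steps must therefore avoid strong acid, oxidants and hydrogenation. The synthesis is hard for two reasons: the C2–C1' bond is flanked by two prenyl groups, so a cross-coupling there would be di-ortho-hindered, and the prenyl groups must go to C2' and C6', not to C4' between the two oxygens. The strategy rests on this feature: O1–C2–C3 is the enolate of a methyl ketone whose carbonyl carbon is already bonded to C1', and C3a and C7a are adjacent ring-A carbons, C3a para and C7a meta to the C6 oxygen, so they can carry two different halogens.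

## Retrosynthetic reasoning

**13 ⇒ 12.** The last operation should only unmask the three phenols, so the three aryl O–acetal bonds are cut. Methoxymethyl ethers are chosen because they tolerate carbonate base, enolates and palladium, and fall off in dilute acid mild enough to spare the prenyl olefins. Benzyl ethers would need hydrogenolysis, which would saturate the side chains. Methyl ethers would need Lewis acids that attack ortho-prenylphenols.

**12 ⇒ 7 + 10.** The furan ring is opened at C3–C3a and O1–C7a. Cutting here means the crowded C2–C1' bond is never formed by a coupling: it is the carbonyl–aryl bond of ketone 7 and is present from the start. Ring A becomes the bromo-iodoarene 10 and O1–C2–C3 becomes the enolisable acetyl group of 7. The forward reaction must arylate the enolate carbon at the iodide-bearing carbon and the enolate oxygen at the bromide-bearing carbon, in that order, because the order decides between a 6- and a 5-oxygenated benzofuran. The gain is convergence: two bonds and the ring in one operation, with one step left afterwards.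

**10 ⇒ 9 ⇒ 8.** The acetal O–C bond and then the C–I bond are cut. Phenol 8 already has bromine meta to oxygen, where C7a needs its halide. Iodine must enter para to the hydroxyl (the future C3a), which is the position the hydroxyl activates most for a mild electrophilic iodination.

**7 ⇒ 6.** Two acetal O–C bonds are cut. Protection is placed after the prenyl transfer because the transfer itself liberates the phenols.

**6 ⇒ 4 (through 5).** The C2'–CH2 and C6'–CH2 bonds are cut and both prenyl groups are returned to oxygen as 1,1-dimethylallyl ethers. Direct electrophilic prenylation of 1 would give mixtures of C2/C6, C4, O- and poly-alkylation. The sigmatropic route delivers each allyl unit intramolecularly to an ortho carbon with allylic inversion, which is why the ether must be the tertiary, reverse-prenyl one. Each target carbon is next to the acetyl group and para to the other oxygen, and both substituents favour that site over C4.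

**4 ⇒ 3 ⇒ 1 + 2.** A tertiary allyl aryl ether cannot be made by direct displacement. The O–C bonds are therefore formed with the propargylic chloride 2, which ionises readily with copper assistance, and the alkynes of 3 are then semi-reduced. Both 1 and 2 are commercial.

## Alternatives that were turned down

**Alternative 1:** The C2'–CH2 and C6'–CH2 bonds would be made last, on the finished 2-arylbenzofuran. The bis(1,1-dimethylallyl) ether A2 would be heated, optionally with a lanthanide Lewis acid, to undergo two [3,3] shifts to the diprenyl resorcinol A1, and desilylation would finish the synthesis.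
- For: the benzofuran is built while ring B is unhindered, the shift itself frees the ring-B phenols so they need no protection at the end, and the pericyclic step is as reliable in kind as step 3 of the chosen route.
- Against: in A2 the C1' substituent is an electron-rich benzofuran-2-yl group, not an acyl acceptor. Only the second oxygen then steers the allyl unit to C2'/C6', and migration to C4' becomes more competitive.
- Against: any misdirected prenyl group is paid for with advanced material and gives isomers that are hard to separate. The free ortho-prenyl resorcinol is also generated hot, next to an acid-sensitive benzofuran.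
- Comparison: the chosen route runs the same rearrangement on the cheap acetophenone 4, where the acetyl group reinforces the regiochemistry and an error costs little. On protecting-group economy Alternative 1 is the stronger.

**Alternative 2:** Ring B would be built de novo. The enone A4 and the malonate A5 would combine under alkoxide by Michael addition (C1'–C2') and Claisen condensation of the methyl ketone onto an ester (C3'–C4') to give the cyclohexanedione A3. Ester removal, dehydrogenation to the resorcinol and deprotection would follow.
- For: every ring-B substituent is fixed by connectivity, so there is no arene regiochemistry question. On this point it is stronger than the chosen route, which relies on directing effects in step 3.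
- Against: the Michael step joins a fully substituted malonate carbon to the β-carbon of an α-substituted enone that is deactivated by an electron-rich heteroaryl group. It is hindered and reversible.
- Against: A3 then needs dealkoxycarbonylation at a quaternary carbon and an oxidative aromatisation in the presence of two prenyl olefins and a benzofuran.
- Comparison: the chosen route keeps ring B aromatic throughout, needs no redox adjustment and is several steps shorter after the key step.

**Alternative 3:** The three bonds at C1', C2' and C6' would be made in one palladium/strained-olefin relay (Catellani reaction). The aryl iodide A7 would be alkylated at both ortho positions by two equivalents of the iodide A8 and terminated by Suzuki coupling with the boronate A9 to give A6.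
- For: three bonds in one operation, and the side chains are placed ortho to the iodide by mechanism. In convergence and positional certainty it is stronger than the chosen route.
- Against: each ortho C–H of A7 is flanked by a MOM ether, so both alkylations occur at doubly flanked positions. The terminating coupling joins a di-ortho-substituted arylpalladium to a 2-heteroarylboron reagent prone to protodeboronation.
- Against: the side chains arrive as two-carbon surrogates, because an allylic halide would react with palladium directly. A6 therefore needs desilylation, oxidation to a labile bis(arylacetaldehyde), a double isopropylidene Wittig reaction and deprotection.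
- Comparison: the chosen route installs the prenyl groups as such and leaves a single step after the key step.

Key step: step 7

## Route

Step 1
Reactants: 1 1-(3,5-dihydroxyphenyl)ethanone; 2 3-chloro-3-methylbut-1-yne
Product: 3 1-[3,5-bis(2-methylbut-3-yn-2-yloxy)phenyl]ethanone
Conditions: 2 (3 equiv), K2CO3, KI (cat.), CuI (cat.), acetone, reflux
Reagents that add atoms: none
Why: Copper-assisted propargylic etherification (Williamson-type, through the copper acetylide of the tertiary chloride, which ionises easily) converts both phenols into 1,1-dimethylpropargyl ethers; the ketone is inert to carbonate.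

Step 2
Reactants: 3 1-[3,5-bis(2-methylbut-3-yn-2-yloxy)phenyl]ethanone
Product: 4 1-[3,5-bis(2-methylbut-3-en-2-yloxy)phenyl]ethanone
Conditions: H2 (1 atm), Pd/CaCO3 poisoned with Pb(OAc)2 (Lindlar catalyst), quinoline, EtOAc, rt, stopped at 2 equiv H2
Reagents that add atoms: none
Why: Lindlar semi-hydrogenation should reduce the terminal alkynes to vinyl groups and stop there when hydrogen uptake is monitored; the aryl ketone and the arene are not reduced on the poisoned catalyst.

Step 3
Reactants: 4 1-[3,5-bis(2-methylbut-3-en-2-yloxy)phenyl]ethanone
Product: 6 1-[3,5-dihydroxy-2,6-bis(3-methylbut-2-enyl)phenyl]ethanone, via mono-Claisen phenol 5 (not isolated)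
Conditions: PhNEt2, 150–170 °C, Ar
Reagents that add atoms: none
Why: Two successive aromatic Claisen rearrangements ([3,3] shift, then tautomerisation of the dienone) move each 1,1-dimethylallyl group from oxygen to an ortho carbon with allylic inversion, giving linear prenyl groups. Migration should go to C2 and C6, because each is next to the acyl acceptor and para to the other oxygen donor, and both effects disfavour C4; the basic solvent suppresses acid-mediated chroman formation.

Step 4
Reactants: 6 1-[3,5-dihydroxy-2,6-bis(3-methylbut-2-enyl)phenyl]ethanone
Product: 7 1-[3,5-bis(methoxymethoxy)-2,6-bis(3-methylbut-2-enyl)phenyl]ethanone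
Conditions: MOMCl, K2CO3, acetone, rt to 50 °C
Reagents that add atoms: chloromethyl methyl ether, COCCl
Why: O-Alkylation of the phenoxides with the reactive α-chloro ether (Williamson-type acetal formation); carbonate is too weak to enolise the ketone, so only the phenols react.

Step 5
Reactants: 8 3-bromophenol
Product: 9 3-bromo-4-iodophenol
Conditions: NIS, TsOH·H2O (cat.), MeCN, rt
Reagents that add atoms: N-iodosuccinimide, O=C1CCC(=O)N1I
Why: Electrophilic aromatic iodination with acid-activated N-iodosuccinimide should take place para to the hydroxyl, the most activated and least hindered position with respect to oxygen, placing iodine next to bromine.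

Step 6
Reactants: 9 3-bromo-4-iodophenol
Product: 10 2-bromo-1-iodo-4-(methoxymethoxy)benzene
Conditions: MOMCl, K2CO3, acetone, rt
Reagents that add atoms: chloromethyl methyl ether, COCCl
Why: Williamson-type O-alkylation of an acidic halophenol; the aryl halides are inert.

Step 7
Reactants: 7 1-[3,5-bis(methoxymethoxy)-2,6-bis(3-methylbut-2-enyl)phenyl]ethanone; 10 2-bromo-1-iodo-4-(methoxymethoxy)benzene
Product: 12 2-[3,5-bis(methoxymethoxy)-2,6-bis(3-methylbut-2-enyl)phenyl]-6-(methoxymethoxy)benzofuran, via α-aryl ketone 11 (not isolated)
Conditions: 7 (1.2 equiv), Pd2(dba)3 (cat.), DPEphos (cat.), Cs2CO3 (3 equiv), toluene, 110 °C, Ar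
Reagents that add atoms: none
Why: Zerovalent palladium on the wide-bite-angle diphosphine inserts into the C–I bond of 10 far faster than into its C–Br bond; the cesium enolate of 7, which can form only at the methyl group, replaces iodide on divalent palladium and C–C reductive elimination gives α-aryl ketone 11 (bond C3–C3a), as in a Buchwald–Hartwig ketone α-arylation. The benzylic methylene of 11 is markedly more acidic than the methyl group of 7, so carbonate now holds it as the enolate. A second oxidative addition at the neighbouring C–Br bond gives an arylpalladium bromide that the enolate oxygen captures as a six-membered oxapalladacycle, and C–O reductive elimination forms O1–C7a. The furan is thus closed as a five-membered ring by intramolecular O-arylation of an enolate; C-arylation is not an option at this stage because it would give a four-membered ring. The closest known reaction type is the palladium-catalysed tandem α-arylation and intramolecular O-arylation of ketones with 1-bromo-2-iodoarenes to give benzofurans. No stereocentre is formed. The step needs site selectivity (carbon to the iodide-bearing carbon para to the MOM ether, oxygen to the bromide-bearing carbon, which puts the ring-A oxygen at C6 and not C5) and mono-arylation; the first follows from the reactivity gap between C–I and C–Br and from the preference of palladium ketone enolates for C–C over C–O reductive elimination when both are open, the second from the crowding of the methylene of 11 between the di-ortho-prenylated aroyl group and the ortho-bromoaryl ring and from the slight excess of 7. The carbonyl of 7 is twisted out of the ring plane by its two ortho prenyl groups, which blocks aldol self-condensation without hindering the remote methyl group, and MOM ethers and trisubstituted olefins are inert to the conditions.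

Step 8
Reactants: 12 2-[3,5-bis(methoxymethoxy)-2,6-bis(3-methylbut-2-enyl)phenyl]-6-(methoxymethoxy)benzofuran
Product: 13 mulberrofuran V, 5-(6-hydroxybenzofuran-2-yl)-4,6-bis(3-methylbut-2-enyl)benzene-1,3-diol
Conditions: 3 M aq. HCl (few equiv), MeOH, 40 °C, stopped at full conversion
Reagents that add atoms: none
Why: Acid-catalysed transacetalisation of the three aryl MOM ethers with methanol, which carries the formaldehyde unit away as its dimethyl acetal; the dilute acid and low temperature should leave the trisubstituted olefins and the benzofuran untouched.

## Compound list

1 | 1-(3,5-dihydroxyphenyl)ethanone | CC(=O)c1cc(O)cc(O)c1 | starting material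
2 | 3-chloro-3-methylbut-1-yne | CC(C)(Cl)C#C | starting material
3 | 1-[3,5-bis(2-methylbut-3-yn-2-yloxy)phenyl]ethanone | CC(=O)c1cc(OC(C)(C)C#C)cc(OC(C)(C)C#C)c1 | intermediate
4 | 1-[3,5-bis(2-methylbut-3-en-2-yloxy)phenyl]ethanone | CC(=O)c1cc(OC(C)(C)C=C)cc(OC(C)(C)C=C)c1 | intermediate
5 | 1-[3-hydroxy-5-(2-methylbut-3-en-2-yloxy)-2-(3-methylbut-2-enyl)phenyl]ethanone | CC(=O)c1cc(OC(C)(C)C=C)cc(O)c1CC=C(C)C | intermediate
6 | 1-[3,5-dihydroxy-2,6-bis(3-methylbut-2-enyl)phenyl]ethanone | CC(=O)c1c(CC=C(C)C)c(O)cc(O)c1CC=C(C)C | intermediate
7 | 1-[3,5-bis(methoxymethoxy)-2,6-bis(3-methylbut-2-enyl)phenyl]ethanone | CC(=O)c1c(CC=C(C)C)c(OCOC)cc(OCOC)c1CC=C(C)C | intermediate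
8 | 3-bromophenol | Oc1cccc(Br)c1 | starting material
9 | 3-bromo-4-iodophenol | Oc1ccc(I)c(Br)c1 | intermediate
10 | 2-bromo-1-iodo-4-(methoxymethoxy)benzene | COCOc1ccc(I)c(Br)c1 | intermediate
11 | 1-[3,5-bis(methoxymethoxy)-2,6-bis(3-methylbut-2-enyl)phenyl]-2-[2-bromo-4-(methoxymethoxy)phenyl]ethanone | COCOc1ccc(CC(=O)c2c(CC=C(C)C)c(OCOC)cc(OCOC)c2CC=C(C)C)c(Br)c1 | intermediate
12 | 2-[3,5-bis(methoxymethoxy)-2,6-bis(3-methylbut-2-enyl)phenyl]-6-(methoxymethoxy)benzofuran | COCOc1ccc2cc(-c3c(CC=C(C)C)c(OCOC)cc(OCOC)c3CC=C(C)C)oc2c1 | intermediate
13 | mulberrofuran V, 5-(6-hydroxybenzofuran-2-yl)-4,6-bis(3-methylbut-2-enyl)benzene-1,3-diol | CC(C)=CCc1c(O)cc(O)c(CC=C(C)C)c1-c1cc2ccc(O)cc2o1 | target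

## Step count and least certain steps

Total: 8 steps. Longest linear sequence: 6 steps (steps 1, 2, 3, 4, 7, 8). The ring-A branch is 2 steps (5, 6) before the union.

**Step 7 (key step).** Three things are most likely to go wrong. Enolisation of the methyl ketone by carbonate may be slow, so the reaction stalls. The enolate of 11 may be arylated a second time by fresh 10 before it closes. The C–Br bond may be lost by reduction. All three come from asking one catalyst to do two different bond formations at one temperature. The fallback separates them and changes the metal for the ring closure. It sets out from 7 and 10. Mono-α-arylation with Pd2(dba)3, Xantphos and NaOtBu in THF at 60 °C, with 7 in excess, should engage only the iodide and allow 11 to be isolated. Copper-catalysed intramolecular O-arylation of its enolate (CuI, 1,10-phenanthroline, K3PO4, DMF, 100 °C; an Ullmann-type closure known for 2-haloaryl ketones) then returns to the route at 12. This path makes no compound outside the list (F0).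

**Step 3.** Part of the allyl transfer may go to C4 between the two oxygens, and the hot ortho-prenylphenol may add its own hydroxyl across the olefin, because the selectivity rests on directing effects and not on blocking. The fallback places the side chains by cross-coupling and sets out from 1. Double MOM protection (MOMCl, K2CO3, acetone) should give 1-[3,5-bis(methoxymethoxy)phenyl]ethanone F1. Two-fold ring bromination with NBS in MeCN, which goes para to each ether oxygen, should give 1-[2,6-dibromo-3,5-bis(methoxymethoxy)phenyl]ethanone F2. A double Stille coupling with tributyl(3-methylbut-2-enyl)stannane (Pd(PPh3)4, DMF, 100 °C) then returns to the route at 7, bypassing steps 1–4.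

**Step 8.** Acid may add the freed C3' and C5' hydroxyls to the neighbouring prenyl olefins (chroman formation) or hydrate the olefins, and formaldehyde equivalents may be captured by the electron-rich rings. The fallback removes acid from the end of the route by changing the protecting group. It sets out from 6 and 9. Silylation (TIPSOTf, 2,6-lutidine, CH2Cl2) should give 1-[2,6-bis(3-methylbut-2-enyl)-3,5-bis(triisopropylsilyloxy)phenyl]ethanone F3 and (3-bromo-4-iodophenoxy)triisopropylsilane F4. The same palladium tandem arylation as in step 7 should give 2-[2,6-bis(3-methylbut-2-enyl)-3,5-bis(triisopropylsilyloxy)phenyl]-6-(triisopropylsilyloxy)benzofuran F5. Buffered fluoride (TBAF, AcOH, THF, 0 °C) then returns to the route at 13.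

**Step 5.** Iodination may occur in part ortho to the hydroxyl (para to bromine), or twice, because the free phenol is highly activated. The fallback masks the phenol first and sets out from 8. O-Methylation (MeI, K2CO3, acetone) gives 1-bromo-3-methoxybenzene F6. Iodination of this anisole (NIS, cat. TFA, MeCN), where para attack dominates, should give 2-bromo-1-iodo-4-methoxybenzene F7. Demethylation with BBr3 in CH2Cl2 at −78 °C to rt then returns to the route at 9.

**Step 2.** Hydrogenation may run past the alkene stage to the saturated tert-pentyl ethers, which cannot rearrange, because terminal vinyl groups are reduced readily. The fallback avoids hydrogen altogether and sets out from 1. Palladium-catalysed allylic etherification (Tsuji–Trost reaction) with tert-butyl 2-methylbut-3-en-2-yl carbonate and Pd(PPh3)4 in THF at 0 °C should give the branched tertiary aryl ether under kinetic control and return to the route at 4. No compound outside the list arises (F0).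

## Further compounds

F0 | step 7 | none | none
F1 | step 3 | 1-[3,5-bis(methoxymethoxy)phenyl]ethanone | CC(=O)c1cc(OCOC)cc(OCOC)c1
F2 | step 3 | 1-[2,6-dibromo-3,5-bis(methoxymethoxy)phenyl]ethanone | CC(=O)c1c(Br)c(OCOC)cc(OCOC)c1Br
F3 | step 8 | 1-[2,6-bis(3-methylbut-2-enyl)-3,5-bis(triisopropylsilyloxy)phenyl]ethanone | CC(=O)c1c(CC=C(C)C)c(O[Si](C(C)C)(C(C)C)C(C)C)cc(O[Si](C(C)C)(C(C)C)C(C)C)c1CC=C(C)C
F4 | step 8 | (3-bromo-4-iodophenoxy)triisopropylsilane | CC(C)[Si](Oc1ccc(I)c(Br)c1)(C(C)C)C(C)C
F5 | step 8 | 2-[2,6-bis(3-methylbut-2-enyl)-3,5-bis(triisopropylsilyloxy)phenyl]-6-(triisopropylsilyloxy)benzofuran | CC(C)[Si](Oc1ccc2cc(-c3c(CC=C(C)C)c(O[Si](C(C)C)(C(C)C)C(C)C)cc(O[Si](C(C)C)(C(C)C)C(C)C)c3CC=C(C)C)oc2c1)(C(C)C)C(C)C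
F6 | step 5 | 1-bromo-3-methoxybenzene | COc1cccc(Br)c1
F7 | step 5 | 2-bromo-1-iodo-4-methoxybenzene | COc1ccc(I)c(Br)c1
F0 | step 2 | none | none
A1 | alternative 1 | 4,6-bis(3-methylbut-2-enyl)-5-[6-(triisopropylsilyloxy)benzofuran-2-yl]benzene-1,3-diol | CC(C)=CCc1c(O)cc(O)c(CC=C(C)C)c1-c1cc2ccc(O[Si](C(C)C)(C(C)C)C(C)C)cc2o1
A2 | alternative 1 | 2-[3,5-bis(2-methylbut-3-en-2-yloxy)phenyl]-6-(triisopropylsilyloxy)benzofuran | C=CC(C)(C)Oc1cc(OC(C)(C)C=C)cc(-c2cc3ccc(O[Si](C(C)C)(C(C)C)C(C)C)cc3o2)c1
A3 | alternative 2 | ethyl 2-[6-(methoxymethoxy)benzofuran-2-yl]-1,3-bis(3-methylbut-2-enyl)-4,6-dioxocyclohexane-1-carboxylate (mixture of diastereomers) | CCOC(=O)C1(CC=C(C)C)C(=O)CC(=O)C(CC=C(C)C)C1c1cc2ccc(OCOC)cc2o1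
A4 | alternative 2 | (3E)-3-[[6-(methoxymethoxy)benzofuran-2-yl]methylidene]-6-methylhept-5-en-2-one | CC(=O)/C(CC=C(C)C)=C/c1cc2ccc(OCOC)cc2o1
A5 | alternative 2 | diethyl 2-(3-methylbut-2-enyl)propanedioate | CCOC(=O)C(CC=C(C)C)C(=O)OCC
A6 | alternative 3 | 2-[2,6-bis[2-(tert-butyldimethylsilyloxy)ethyl]-3,5-bis(methoxymethoxy)phenyl]-6-(methoxymethoxy)benzofuran | COCOc1ccc2cc(-c3c(CCO[Si](C)(C)C(C)(C)C)c(OCOC)cc(OCOC)c3CCO[Si](C)(C)C(C)(C)C)oc2c1
A7 | alternative 3 | 1-iodo-3,5-bis(methoxymethoxy)benzene | COCOc1cc(I)cc(OCOC)c1
A8 | alternative 3 | tert-butyl(2-iodoethoxy)dimethylsilane | CC(C)(C)[Si](C)(C)OCCI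
A9 | alternative 3 | 2-[6-(methoxymethoxy)benzofuran-2-yl]-4,4,5,5-tetramethyl-1,3,2-dioxaborolane | COCOc1ccc2cc(B3OC(C)(C)C(C)(C)O3)oc2c1
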